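**Slow partner.** I started from the slowness of these flasks: a coupling partner that stays for hours meets whatever acceptors stand there, and the recipes differ in when it meets them.

all flasks: time 25 h

| flask | substrate | coupling partner | remark |
|---|---|---|---|
| ash | 0.10 M | 0.0800 M | everything together at the start |
| oak | 0.10 M | 0.0800 M (in portions, 2, over 20 h) | first portion at the start, last at 20 h |
| birch | 0.10 M | 0.0800 M (fed, over 20 h) | all else is in the flask from the start; the feed brings no volume worth counting |
| larch | 0.10 M (fed, over 20 h) | 0.0800 M | all else is in the flask from the start; the feed brings no volume worth counting |

    coupling partner + mono adduct → double product (k1 = 1.0 M⁻¹ h⁻¹)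
    substrate ⇌ dormant form (K2 = 0.48, k2 = 0.33 h⁻¹)
    mono adduct ⇌ isomer of the product (K3 = 1.7, k3 = 0.0060 h⁻¹)
    substrate + coupling partner → mono adduct (k4 = 1.2 M⁻¹ h⁻¹)
    coupling partner + double product → tris adduct (k5 = 0.44 M⁻¹ h⁻¹)

* the flask that comes out highest in share of mono adduct in mono adduct plus double product, or "all alike" when all lie within 1.5 percentage points (ash / oak / birch / larch / all alike)
* share of mono adduct in mono adduct plus double product at the end, ash
* share of mono adduct in mono adduct plus double product at the end, oak
* share of mono adduct in mono adduct plus double product at the end, birch
* share of mono adduct in mono adduct plus double product at the end, larch

**Bench rule.** The bench rule says that a limiting reagent, here the coupling partner at 80.0% of the substrate charge, lands on the substrate in excess, which promises a share of 100%.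

**Its border.** That rule asks for a selectivity factor far below one. In ash, with each step's forward rate taken alone and the amounts as charged, the substrate goes dormant faster than it couples, with half-lives of 2.1 h against 7.2 h, so I treated substrate and dormant form as one pool and took the selectivity factor, the constant of mono adduct over that of the pool, as 1.23, which is above one, so the rule fails.

**Both ends.** Since this factor stays below two, I let each lost substrate leave an acceptor about as good, so the partner decays pseudo-first-order with lifetime 12.3 h, and the pool falls as the exponential of minus the uptake, the partner taken up as a fraction of the substrate charge. In this reckoning, with isomer of the product counted as mono adduct and tris adduct as double product, the share runs from 100% at no uptake to 59.5% at full uptake.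

**Four uptakes.** My uptakes were 0.695 for ash, 0.481 for oak, 0.536 for birch and, more roughly, counting larch's clock from the mean arrival of its substrate, 0.563. These gave shares of 63.9%, 73.7%, 71.0% and 69.8%, with oak highest.

**The forecast.** The forecast gave 66.5% for ash, 75% for oak, 73% for birch and 67% for larch, and chose oak, holding that “holding the partner back (oak, birch) lowers that exposure and spares the mono adduct”. Its figures are not mine, though its flasks stand in the same order.

**The result.** The simulation gave 65.9% for ash, 75.1% for oak, 72.8% for birch and 68.1% for larch, with oak highest. The forward half-life of isomerisation in ash is 120 h, long against 25 h. Oak kept 40% of its partner, an uptake of 0.482, and the selectivity factor turns that into 28.2% of the substrate charged as mono adduct and isomer together, where oak held 26.0% and 2.45%.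

**Longer ash.** For ash left until 2.5 d, the same factor gave me 59.8%. That flask gives 58.8%, with 1.04% of its partner left.

All constants are those of an exercise, and the outcome is calculated.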